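## Structural features

The target is a flavonol: a 4H-chromen-4-one in which benzo ring A and pyranone ring C share the C4a–C8a bond, with a 4-hydroxy-3-methoxyphenyl ring B on C2 and a hydroxyl on C3. Ring A is substituted everywhere except C6: a hydroxyl on C5 (hydrogen-bonded to the C4 carbonyl), a 3-methylbut-2-enyl (prenyl) ether on O7 and a methyl ether on O8. There is no stereocenter, and the prenyl double bond carries two identical methyl groups, so no configuration has to be set. The fragile groups are the prenyl aryl ether (lost to acid, Lewis acid or hydrogenolysis, and prone to Claisen shift on heating) and the electron-rich 3-hydroxypyranone and phenols, which oxidize in air under base. The real difficulty is the five oxygens: O3, O5 and O4' must end free, O8 methylated and O7 prenylated, and O7 and O8 are neighbours on one ring. The key step uses exactly this pair. C8 enters as a methoxy-bearing carbene carbon on C8a and C7 as carbon monoxide, so O8 is born as a methyl ether and O7 as the only free hydroxyl. The C8a=C4a double bond of ring C and a two-carbon enol ether on C4a (C5 and C6) supply the rest of ring A.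

## Logic of the disconnections

22 back to 21: the three O–Si bonds at O3, O5 and O4' are cut. All free hydroxyls are unmasked in one operation, so the last step only has to be a fluoride cleavage that is buffered and leaves the prenyl ether alone.

21 back to 19 and 20: the O7–CH2 bond is cut. This removes the acid-sensitive side chain until the penultimate step. It demands that 19 carry exactly one free hydroxyl and that the alkylation be neutral.

19 back to 16: the C6–C7 and C7–C8 bonds are cut and ring A is opened, C7 leaving as carbon monoxide. The whole benzo ring and three of its oxygens are traced to a carbene carbon (C8, with its methoxy group), a carbonyl ligand (C7, O7) and a silyl enol ether (C5, C6, O5). The forward step needs the carbene and the vinyl group on adjacent carbons of ring C, carbonyl insertion faster than other cyclization paths, and light that does not excite the pyranone.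

16 back to 12 and 13: the C8–C8a bond and the O8–CH3 bond are cut. The metal fragment becomes a purchased carbonyl complex and the organic part a pyranone with a C8a–H. The forward step demands selective metalation of that C–H next to an enol silyl ether. The silicon on the vinyl oxygen sits 1,4 to the carbanion, so it must be a bulky group that does not migrate, and the methylating agent must be limited to one equivalent.

12 back to 11, then to 8 and 9: the vinyl O–Si bond is cut, then the bond from C4a to the acetyl carbon. The enol ether reduces to a methyl ketone and the ketone to a cross-coupling of a C4a bromide with a purchased acetyl-anion equivalent. This demands a bromine placed on C4a with certainty.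

8 back to 7, 6 and 5: the two O–Si bonds are cut, then the C4=O bond is traced to a C4 bromine, and the pyranone to a ring-expanded hemiacetal and a furyl carbinol. Two reasons dictate this cut. A ring-expanded furfuryl alcohol without a substituent at C4 is two electrons short of a 4-pyranone. Electrophilic bromination of the finished pyranone would also have to compete with electron-rich ring B. Both are solved by carrying C4 and C4a as the two bromines of a dibromofuran. The forward steps demand an oxidant that attacks the furan and not the arene, and a hydrolysis that replaces only the C4 bromine.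

5 back to 2 and 3, and 2 back to 1: the C2–C3 bond (carbinol carbon to furan carbon) is cut, then the aryl O–Si bond. The entire carbon skeleton of rings B and C reduces to two purchased compounds. The forward step demands metalation of the furan next to bromine without halogen–metal exchange.

## Other disconnections considered

Alternative 1: The cut is through ring C at O1–C2 and C3–C4, separating 4,6-bis(benzyloxy)-2-hydroxy-3-methoxybenzaldehyde (A1) from (E)-1-(benzyloxy)-2-methoxy-4-(2-nitroethenyl)benzene (A2). In the forward step an amine base would add the phenoxide of A1 to the nitroalkene of A2 and the nitronate to the aldehyde, and dehydration would give the racemic 3-nitro-2H-chromene A3.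
- In its favour: it is convergent, uses only polar, base-mediated chemistry, and forms two skeletal bonds and one ring in one operation. In bond count it is the equal of the chosen key step, and in operational simplicity and convergence it is the better.
- Against it: A3 has the wrong oxidation pattern in ring C (nitrogen on C3, C4 as CH), so several redox steps would be needed to reach the 3-hydroxy-4-ketone, and its C2 stereocenter is made only to be destroyed.
- It builds ring C, whereas the difficulty lies in ring A: A1 must already hold the 5,7,8-oxygen pattern, and with O5 and O7 both benzylated, prenylation after debenzylation would have to pick O7 among four free hydroxyls without structural help.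
- Comparison: on mechanism the alternative is the more predictable; on structure the chosen plan is better because it delivers O7 as the single free hydroxyl. On step economy the alternative should be shorter before its key step and longer after it, so roughly equal overall.

Alternative 2: The cut is the O1–C8a bond. The precursor is the 2-benzoyloxy-1,3-diketone A4, whose ring A is a 2-hydroxy-5-methoxy-4-prenyloxyphenyl group. Anodic oxidation in methanol would turn the para-methoxyphenol into a quinone monoketal, the diketone enol oxygen would add at C8a, and loss of methanol would rearomatize ring A to give A5.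
- In its favour: ring A comes from a benzene starting material with all its oxygens in place and differentiated, the prenyl group is already on O7, and only two benzoates remain to be removed. On step economy and on the length of the endgame this alternative is the better of the two, and on oxygen differentiation it is the equal.
- Against it: the oxidation must single out the acyl-deactivated phenol in the presence of a trisubstituted alkene, an electron-rich ring B and an oxidizable enol.
- Further risks are that methanol may intercept the monoketal, that the ambident enol may attack through carbon, and that the 2-acyloxy-1,3-diketone may undergo acyl shift or retro-Claisen cleavage in methanolic electrolyte.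
- Comparison: the alternative forms one C–O bond where the chosen plan forms two C–C bonds. Its selectivity rests on a narrow window of oxidation potentials, whereas the regiochemistry of the chosen step is fixed by connectivity.

Alternative 3: The cut is C4a–C5 in the key step and C8–C8a in the step before, leading to the 4-hydroxy-4-(pyranon-2-yl)cyclobutenone A6, made by adding a C8a-lithiated pyranone to a 3-benzyloxycyclobutenedione. Heating A6 would open the four-membered ring to a dienylketene whose ketene carbon closes on C4a, giving the 5,8-hydroquinone A7.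
- In its favour: the step is thermal and metal-free, and the pyranone partner needs no substituent on C4a, so two steps of the chosen route (cross-coupling and enol silylation) would be saved. In these respects it is the better; in its reliance on a C8a-lithiated pyranone it is the equal.
- Against it: the two new oxygens appear as free O5 and O8 with O7 benzylated. O8 would have to be methylated selectively, all benzyl groups removed before any prenyl group is present, and O7 then prenylated among four free hydroxyls.
- In addition, A7 is an air-sensitive para-hydroquinone, and the monosubstituted squarate is not a stock compound.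
- Comparison: both plans build ring A on ring C through a dienylketene and a 6π closure. The alternative generates the ketene more simply; the chosen plan places the ketene carbon at C7 and so gives the oxygen pattern the target needs. Overall step count should be similar, with the alternative shorter before and longer after the key step.

Key step: step 9

Remark on the chemistry: flavone numbering (O1, C2–C4, C4a, C5–C8, C8a) is used for every intermediate. TBS is tert-butyldimethylsilyl and TIPS is triisopropylsilyl. The silyl group on the vinyl oxygen is TIPS and not TBS because it sits 1,4 to the C8a carbanion of step 8.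

## Route

Step 1
Reactants: 1 4-hydroxy-3-methoxybenzaldehyde (vanillin)
Product: 2 4-[(tert-butyldimethylsilyl)oxy]-3-methoxybenzaldehyde
Conditions: TBSCl, imidazole, DMF, rt
Reagents that add atoms: tert-butyldimethylsilyl chloride, CC(C)(C)[Si](C)(C)Cl
Why: Standard imidazole-promoted silylation of a phenol; the silyl ether removes the acidic proton before the organolithium step and is lost again, by design, in step 4.

Step 2
Reactants: 3 3,4-dibromofuran; 2 4-[(tert-butyldimethylsilyl)oxy]-3-methoxybenzaldehyde
Product: 5 (3,4-dibromofuran-2-yl){4-[(tert-butyldimethylsilyl)oxy]-3-methoxyphenyl}methanol (racemic), via (3,4-dibromofuran-2-yl)lithium 4 (not isolated)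
Conditions: LiN(iPr)2, THF, −78 °C; then 2, −78 °C; aq. NH4Cl
Reagents that add atoms: none
Why: The C2–H of 3,4-dibromofuran, flanked by the ring oxygen and a bromine, is removed by a lithium amide at −78 °C (directed α-metalation, no halogen–lithium exchange with an amide base), and the furyllithium adds 1,2 to the non-enolizable aldehyde; the carbinol stereocenter forms racemic and is erased in step 4.

Step 3
Reactants: 5 (3,4-dibromofuran-2-yl){4-[(tert-butyldimethylsilyl)oxy]-3-methoxyphenyl}methanol
Product: 6 4,5-dibromo-2-{4-[(tert-butyldimethylsilyl)oxy]-3-methoxyphenyl}-6-hydroxy-2H-pyran-3(6H)-one (racemic, both anomers)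
Conditions: mCPBA, CH2Cl2, 0 °C to rt; aq. Na2S2O3/NaHCO3 wash
Reagents that add atoms: 3-chloroperoxybenzoic acid, OOC(=O)c1cccc(Cl)c1
Why: Achmatowicz rearrangement: the peracid oxidizes the furan, the ring opens to a cis-enedione and the carbinol oxygen closes onto the aldehyde as a six-membered hemiacetal; a peracid is chosen because, unlike NBS or bromine, it does not halogenate electron-rich ring B; the two stereocenters are uncontrolled and both disappear in step 4.

Step 4
Reactants: 6 4,5-dibromo-2-{4-[(tert-butyldimethylsilyl)oxy]-3-methoxyphenyl}-6-hydroxy-2H-pyran-3(6H)-one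
Product: 7 5-bromo-3-hydroxy-2-(4-hydroxy-3-methoxyphenyl)-4H-pyran-4-one
Conditions: 3 M aq. HCl, 1,4-dioxane, 80 °C
Reagents that add atoms: water, O
Why: Acid-promoted aromatization of a 4-halo-6-hydroxy-2H-pyran-3(6H)-one, the second stage of the halogen-based maltol synthesis: enolization toward C2 and loss of the anomeric hydroxyl give a pyrylium ion, water adds at C4 (para to the ring oxygen, the only bromine-bearing carbon that is electrophilic in the cation) and HBr is lost, leaving the C4a bromine; hot acid also removes the aryl silyl ether, which is intended because step 5 silylates both hydroxyls.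

Step 5
Reactants: 7 5-bromo-3-hydroxy-2-(4-hydroxy-3-methoxyphenyl)-4H-pyran-4-one
Product: 8 5-bromo-3-[(tert-butyldimethylsilyl)oxy]-2-{4-[(tert-butyldimethylsilyl)oxy]-3-methoxyphenyl}-4H-pyran-4-one
Conditions: TBSCl (2.5 equiv), imidazole, DMF, rt
Reagents that add atoms: tert-butyldimethylsilyl chloride, CC(C)(C)[Si](C)(C)Cl
Why: Imidazole-promoted silylation of the phenol and of the acidic enolic 3-hydroxyl, as practised on maltol and flavonols; any aryl silyl ether that survived step 4 converges on the same product.

Step 6
Reactants: 8 5-bromo-3-[(tert-butyldimethylsilyl)oxy]-2-{4-[(tert-butyldimethylsilyl)oxy]-3-methoxyphenyl}-4H-pyran-4-one; 9 tributyl(1-ethoxyvinyl)stannane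
Product: 11 5-acetyl-3-[(tert-butyldimethylsilyl)oxy]-2-{4-[(tert-butyldimethylsilyl)oxy]-3-methoxyphenyl}-4H-pyran-4-one, via 1-ethoxyvinyl pyranone 10 (not isolated)
Conditions: Pd(PPh3)4 (5 mol %), toluene, 100 °C; then 1 M aq. HCl, THF, 0 °C to rt
Reagents that add atoms: water, O
Why: Stille coupling at the only C–Br bond, an α-bromo enone of the kind that couples readily in 3-bromochromones, followed by dilute-acid hydrolysis of the 1-ethoxyvinyl group to the methyl ketone; fluoride work-up is avoided and brief cold dilute acid leaves the silyl ethers in place.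

Step 7
Reactants: 11 5-acetyl-3-[(tert-butyldimethylsilyl)oxy]-2-{4-[(tert-butyldimethylsilyl)oxy]-3-methoxyphenyl}-4H-pyran-4-one
Product: 12 3-[(tert-butyldimethylsilyl)oxy]-2-{4-[(tert-butyldimethylsilyl)oxy]-3-methoxyphenyl}-5-{1-[(triisopropylsilyl)oxy]vinyl}-4H-pyran-4-one
Conditions: TIPSOTf, Et3N, CH2Cl2, 0 °C
Reagents that add atoms: triisopropylsilyl trifluoromethanesulfonate, CC(C)[Si](C(C)C)(C(C)C)OS(=O)(=O)C(F)(F)F
Why: Soft enolization and O-silylation of a methyl ketone with a silyl triflate and a tertiary amine; the methyl group is the only enolizable position, and the triisopropylsilyl group is chosen for its low tendency to migrate from oxygen to carbon in step 8.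

Step 8
Reactants: 12 3-[(tert-butyldimethylsilyl)oxy]-2-{4-[(tert-butyldimethylsilyl)oxy]-3-methoxyphenyl}-5-{1-[(triisopropylsilyl)oxy]vinyl}-4H-pyran-4-one; 13 hexacarbonylchromium, Cr(CO)6
Product: 16 pentacarbonyl{methoxy[5-(tert-butyldimethylsilyloxy)-6-(4-(tert-butyldimethylsilyloxy)-3-methoxyphenyl)-4-oxo-3-(1-(triisopropylsilyloxy)vinyl)-4H-pyran-2-yl]methylidene}chromium, via C8a-lithiated pyranone 14 (not isolated), via lithium acylchromate 15 (not isolated)
Conditions: lithium 2,2,6,6-tetramethylpiperidide, THF, −78 °C; Cr(CO)6, −78 to 0 °C; then MeOTf (1.0 equiv), CH2Cl2, −20 °C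
Reagents that add atoms: methyl trifluoromethanesulfonate, COS(=O)(=O)C(F)(F)F
Why: Fischer carbene synthesis: the C8a–H, next to the ring oxygen and β to the C4 carbonyl, is the most acidic C–H (chromones are lithiated at the corresponding C2 by hindered lithium amides), the vinyllithium adds to a carbonyl ligand of Cr(CO)6, and one equivalent of a hard methylating agent alkylates the acylate oxygen; low temperature and the bulky silyl group suppress 1,4 oxygen-to-carbon silyl migration, and the limited methyl triflate spares the C4 carbonyl oxygen.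

Step 9
Reactants: 16 pentacarbonyl{methoxy[5-(tert-butyldimethylsilyloxy)-6-(4-(tert-butyldimethylsilyloxy)-3-methoxyphenyl)-4-oxo-3-(1-(triisopropylsilyloxy)vinyl)-4H-pyran-2-yl]methylidene}chromium
Product: 19 3-[(tert-butyldimethylsilyl)oxy]-2-{4-[(tert-butyldimethylsilyl)oxy]-3-methoxyphenyl}-7-hydroxy-8-methoxy-5-[(triisopropylsilyl)oxy]-4H-chromen-4-one, via chromium-bound dienylketene 17 (not isolated), via ring A cyclohexadienone 18 (not isolated)
Conditions: hν (blue LEDs, 450 nm, Pyrex), CO (1 atm), THF, rt; then air, silica filtration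
Reagents that add atoms: none
Why: Visible light excites the metal-to-ligand charge-transfer band of 16 and a cis carbonyl ligand migrates onto the carbene carbon, forming the C7–C8 bond and the chromium-bound methoxy ketene 17. In 17 the ketene C7=C8, the ring C double bond C8a=C4a and the silyloxyvinyl C5=C6 form a hexatriene held s-cis at its central bond by the ring, and thermal 6π electrocyclization forms C6–C7 and closes ring A as a six-membered carbocycle (18); because C6 is the nucleophilic end of a silyl enol ether and C7 a ketene carbon, the same bond would also form by a stepwise polar addition. Enolization of 18 with loss of one C6 hydrogen aromatizes ring A to the phenol 19. The closest known reaction type is the photochemical benzannulation of dienyl(alkoxy)carbene complexes of chromium under carbon monoxide, which gives ortho-alkoxyphenols. No stereocenter is formed. The step needs carbonyl insertion to win over insertion-free cyclization to a five-membered ring and over photoreactions of the pyranone; light above 400 nm addresses only the carbene chromophore, and the CO atmosphere supports ketene formation and returns the zerovalent chromium fragment as Cr(CO)6. Regiochemistry is not a variable: the carbene methoxy group must end on C8 and the inserted carbonyl oxygen on C7, so O7 is the only free hydroxyl.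

Step 10
Reactants: 19 3-[(tert-butyldimethylsilyl)oxy]-2-{4-[(tert-butyldimethylsilyl)oxy]-3-methoxyphenyl}-7-hydroxy-8-methoxy-5-[(triisopropylsilyl)oxy]-4H-chromen-4-one; 20 3-methylbut-2-en-1-ol
Product: 21 3-[(tert-butyldimethylsilyl)oxy]-2-{4-[(tert-butyldimethylsilyl)oxy]-3-methoxyphenyl}-8-methoxy-7-[(3-methylbut-2-en-1-yl)oxy]-5-[(triisopropylsilyl)oxy]-4H-chromen-4-one
Conditions: PPh3, diisopropyl azodicarboxylate, THF, 0 °C to rt
Reagents that add atoms: none
Why: Mitsunobu etherification of the single free phenol, acidified by the para C4 carbonyl, with a primary allylic alcohol; the neutral conditions leave the three silyl ethers alone and substitution at the primary carbon keeps the linear prenyl connectivity.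

Step 11
Reactants: 21 3-[(tert-butyldimethylsilyl)oxy]-2-{4-[(tert-butyldimethylsilyl)oxy]-3-methoxyphenyl}-8-methoxy-7-[(3-methylbut-2-en-1-yl)oxy]-5-[(triisopropylsilyl)oxy]-4H-chromen-4-one
Product: 22 3,5-dihydroxy-2-(4-hydroxy-3-methoxyphenyl)-8-methoxy-7-[(3-methylbut-2-en-1-yl)oxy]-4H-chromen-4-one
Conditions: Bu4NF (3.5 equiv), AcOH (3.5 equiv), THF, 0 °C to rt
Reagents that add atoms: none
Why: Fluoride cleavage of the two aryl silyl ethers and the enol silyl ether, the peri carbonyl easing loss of the C5 group; acetic acid buffers the phenoxides so the flavonol is not oxidized under basic conditions, and the prenyl ether is inert to fluoride.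

## Compound list

1 | 4-hydroxy-3-methoxybenzaldehyde (vanillin) | COc1cc(C=O)ccc1O | starting material
2 | 4-[(tert-butyldimethylsilyl)oxy]-3-methoxybenzaldehyde | COc1cc(C=O)ccc1O[Si](C)(C)C(C)(C)C | intermediate
3 | 3,4-dibromofuran | Brc1cocc1Br | starting material
4 | (3,4-dibromofuran-2-yl)lithium | [Li]c1occ(Br)c1Br | intermediate
5 | (3,4-dibromofuran-2-yl){4-[(tert-butyldimethylsilyl)oxy]-3-methoxyphenyl}methanol, racemic | COc1cc(C(O)c2occ(Br)c2Br)ccc1O[Si](C)(C)C(C)(C)C | intermediate
6 | 4,5-dibromo-2-{4-[(tert-butyldimethylsilyl)oxy]-3-methoxyphenyl}-6-hydroxy-2H-pyran-3(6H)-one, racemic, both anomers | COc1cc(C2OC(O)C(Br)=C(Br)C2=O)ccc1O[Si](C)(C)C(C)(C)C | intermediate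
7 | 5-bromo-3-hydroxy-2-(4-hydroxy-3-methoxyphenyl)-4H-pyran-4-one | COc1cc(-c2occ(Br)c(=O)c2O)ccc1O | intermediate
8 | 5-bromo-3-[(tert-butyldimethylsilyl)oxy]-2-{4-[(tert-butyldimethylsilyl)oxy]-3-methoxyphenyl}-4H-pyran-4-one | COc1cc(-c2occ(Br)c(=O)c2O[Si](C)(C)C(C)(C)C)ccc1O[Si](C)(C)C(C)(C)C | intermediate
9 | tributyl(1-ethoxyvinyl)stannane | CCCC[Sn](CCCC)(CCCC)C(=C)OCC | starting material
10 | 3-[(tert-butyldimethylsilyl)oxy]-2-{4-[(tert-butyldimethylsilyl)oxy]-3-methoxyphenyl}-5-(1-ethoxyvinyl)-4H-pyran-4-one | CCOC(=C)c1coc(-c2ccc(O[Si](C)(C)C(C)(C)C)c(OC)c2)c(O[Si](C)(C)C(C)(C)C)c1=O | intermediate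
11 | 5-acetyl-3-[(tert-butyldimethylsilyl)oxy]-2-{4-[(tert-butyldimethylsilyl)oxy]-3-methoxyphenyl}-4H-pyran-4-one | CC(=O)c1coc(-c2ccc(O[Si](C)(C)C(C)(C)C)c(OC)c2)c(O[Si](C)(C)C(C)(C)C)c1=O | intermediate
12 | 3-[(tert-butyldimethylsilyl)oxy]-2-{4-[(tert-butyldimethylsilyl)oxy]-3-methoxyphenyl}-5-{1-[(triisopropylsilyl)oxy]vinyl}-4H-pyran-4-one | C=C(O[Si](C(C)C)(C(C)C)C(C)C)c1coc(-c2ccc(O[Si](C)(C)C(C)(C)C)c(OC)c2)c(O[Si](C)(C)C(C)(C)C)c1=O | intermediate
13 | hexacarbonylchromium, Cr(CO)6 | O=C=[Cr](=C=O)(=C=O)(=C=O)(=C=O)=C=O | starting material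
14 | {5-(tert-butyldimethylsilyloxy)-6-[4-(tert-butyldimethylsilyloxy)-3-methoxyphenyl]-4-oxo-3-[1-(triisopropylsilyloxy)vinyl]-4H-pyran-2-yl}lithium | [Li]c1oc(-c2ccc(O[Si](C)(C)C(C)(C)C)c(OC)c2)c(O[Si](C)(C)C(C)(C)C)c(=O)c1C(=C)O[Si](C(C)C)(C(C)C)C(C)C | intermediate
15 | lithium pentacarbonyl{oxido[5-(tert-butyldimethylsilyloxy)-6-(4-(tert-butyldimethylsilyloxy)-3-methoxyphenyl)-4-oxo-3-(1-(triisopropylsilyloxy)vinyl)-4H-pyran-2-yl]methylidene}chromate | [Li+].[O-]C(=[Cr](=C=O)(=C=O)(=C=O)(=C=O)=C=O)c1oc(-c2ccc(O[Si](C)(C)C(C)(C)C)c(OC)c2)c(O[Si](C)(C)C(C)(C)C)c(=O)c1C(=C)O[Si](C(C)C)(C(C)C)C(C)C | intermediate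
16 | pentacarbonyl{methoxy[5-(tert-butyldimethylsilyloxy)-6-(4-(tert-butyldimethylsilyloxy)-3-methoxyphenyl)-4-oxo-3-(1-(triisopropylsilyloxy)vinyl)-4H-pyran-2-yl]methylidene}chromium | COC(=[Cr](=C=O)(=C=O)(=C=O)(=C=O)=C=O)c1oc(-c2ccc(O[Si](C)(C)C(C)(C)C)c(OC)c2)c(O[Si](C)(C)C(C)(C)C)c(=O)c1C(=C)O[Si](C(C)C)(C(C)C)C(C)C | intermediate
17 | 2-methoxy-2-{5-(tert-butyldimethylsilyloxy)-6-[4-(tert-butyldimethylsilyloxy)-3-methoxyphenyl]-4-oxo-3-[1-(triisopropylsilyloxy)vinyl]-4H-pyran-2-yl}ethen-1-one (the dienylketene; held on a carbonylchromium fragment in the flask, drawn metal-free) | COC(=C=O)c1oc(-c2ccc(O[Si](C)(C)C(C)(C)C)c(OC)c2)c(O[Si](C)(C)C(C)(C)C)c(=O)c1C(=C)O[Si](C(C)C)(C(C)C)C(C)C | intermediate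
18 | 3-[(tert-butyldimethylsilyl)oxy]-2-{4-[(tert-butyldimethylsilyl)oxy]-3-methoxyphenyl}-8-methoxy-5-[(triisopropylsilyl)oxy]-6H-chromene-4,7-dione | COC1=C2OC(-c3ccc(O[Si](C)(C)C(C)(C)C)c(OC)c3)=C(O[Si](C)(C)C(C)(C)C)C(=O)C2=C(O[Si](C(C)C)(C(C)C)C(C)C)CC1=O | intermediate
19 | 3-[(tert-butyldimethylsilyl)oxy]-2-{4-[(tert-butyldimethylsilyl)oxy]-3-methoxyphenyl}-7-hydroxy-8-methoxy-5-[(triisopropylsilyl)oxy]-4H-chromen-4-one | O=c1c(O[Si](C)(C)C(C)(C)C)c(-c2ccc(O[Si](C)(C)C(C)(C)C)c(OC)c2)oc2c(OC)c(O)cc(O[Si](C(C)C)(C(C)C)C(C)C)c12 | intermediate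
20 | 3-methylbut-2-en-1-ol (prenol) | CC(C)=CCO | starting material
21 | 3-[(tert-butyldimethylsilyl)oxy]-2-{4-[(tert-butyldimethylsilyl)oxy]-3-methoxyphenyl}-8-methoxy-7-[(3-methylbut-2-en-1-yl)oxy]-5-[(triisopropylsilyl)oxy]-4H-chromen-4-one | COc1cc(-c2oc3c(OC)c(OCC=C(C)C)cc(O[Si](C(C)C)(C(C)C)C(C)C)c3c(=O)c2O[Si](C)(C)C(C)(C)C)ccc1O[Si](C)(C)C(C)(C)C | intermediate
22 | 3,5-dihydroxy-2-(4-hydroxy-3-methoxyphenyl)-8-methoxy-7-[(3-methylbut-2-en-1-yl)oxy]-4H-chromen-4-one | COc1cc(-c2oc3c(OC)c(OCC=C(C)C)cc(O)c3c(=O)c2O)ccc1O | target

## Step count and risks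

Total: 11 steps. Longest linear sequence: 11 steps (1 to 22); compounds 3, 9, 13 and 20 are purchased and enter directly.

Step 9 (key step). Most likely to go wrong: cyclization of the dienyl carbene without carbonyl insertion, or light-induced rearrangement of the pyranone, because the carbene sits on an electron-poor, hindered heteroaryl carbon and ketene formation may be slow. Fallback: the same dienylketene is generated without chromium. The route is left at 12 and rejoined at 19.
- Lithiation of 12 as in step 8, transmetalation with ZnCl2 and alkylation with methyl 2-chloro-2-methoxyacetate should give methyl 2-methoxy-2-{5-(tert-butyldimethylsilyloxy)-6-[4-(tert-butyldimethylsilyloxy)-3-methoxyphenyl]-4-oxo-3-[1-(triisopropylsilyloxy)vinyl]-4H-pyran-2-yl}acetate F1.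
- Neutral ester cleavage with Me3SnOH in 1,2-dichloroethane should give the corresponding 2-methoxy-2-(pyran-2-yl)acetic acid F2.
- 1-Chloro-N,N,2-trimethylprop-1-en-1-amine should convert it to the 2-methoxy-2-(pyran-2-yl)acetyl chloride F3.
- Et3N in warm toluene should dehydrochlorinate F3 to the metal-free ketene 17, which closes to 18 and tautomerizes to 19.

Step 8. Most likely to go wrong: migration of silicon from the vinyl oxygen to the C8a carbanion, fragmentation of the lithiated pyranone on warming, or methylation at the C4 carbonyl oxygen. The anion must survive until it meets the sparingly soluble Cr(CO)6. Fallback: the carbene is built before any silicon is placed on the vinyl oxygen. The route is left at 10 (isolated by omitting the acid treatment of step 6) and rejoined at 16.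
- The same metalation, Cr(CO)6 addition and O-methylation on 10, where the ethoxy oxygen can only chelate lithium, should give pentacarbonyl{[3-(1-ethoxyvinyl)-5-(tert-butyldimethylsilyloxy)-6-(4-(tert-butyldimethylsilyloxy)-3-methoxyphenyl)-4-oxo-4H-pyran-2-yl](methoxy)methylidene}chromium F4.
- Cold dilute aqueous acid should hydrolyse the enol ether to pentacarbonyl{[3-acetyl-5-(tert-butyldimethylsilyloxy)-6-(4-(tert-butyldimethylsilyloxy)-3-methoxyphenyl)-4-oxo-4H-pyran-2-yl](methoxy)methylidene}chromium F5.
- TIPSOTf and Et3N should then give 16.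

Step 3. Most likely to go wrong: slow oxidation of the electron-poor dibromofuran, so that the peracid is consumed unproductively; stronger halogen oxidants cannot be used because they would halogenate ring B. Fallback: the oxidation is run before ring B is attached. The route is left at 3 and rejoined at 7.
- Furyllithium 4 and paraformaldehyde should give (3,4-dibromofuran-2-yl)methanol F6.
- NBS in buffered aqueous THF should give 4,5-dibromo-6-hydroxy-2H-pyran-3(6H)-one F7.
- Hot aqueous HCl should give 5-bromo-3-hydroxy-4H-pyran-4-one F8.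
- Iodine in aqueous Na2CO3 should iodinate ortho to the enolic hydroxyl to give 5-bromo-3-hydroxy-2-iodo-4H-pyran-4-one F9.
- Suzuki coupling of the more reactive C2 iodide with purchased 2-methoxy-4-(4,4,5,5-tetramethyl-1,3,2-dioxaborolan-2-yl)phenol (Pd(PPh3)4, K2CO3, dioxane–water) should give 7.

Step 4. Most likely to go wrong: attack of water at the β-bromo enone carbon C4a before ionization to the pyrylium, giving displacement of the wrong bromine, or acid-induced cleavage at the benzylic C2–O1 bond. Fallback: a series with a single bromine, so that the hydrolysis has no choice, and C4a is brominated late. The route is left at 2 and rejoined at 8.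
- 3-Bromofuran, lithiated at C2 with LiN(iPr)2, and 2 should give (3-bromofuran-2-yl){4-[(tert-butyldimethylsilyl)oxy]-3-methoxyphenyl}methanol F10.
- mCPBA should give 4-bromo-2-{4-[(tert-butyldimethylsilyl)oxy]-3-methoxyphenyl}-6-hydroxy-2H-pyran-3(6H)-one F11.
- Hot aqueous HCl should give 3-hydroxy-2-(4-hydroxy-3-methoxyphenyl)-4H-pyran-4-one F12.
- TBSCl and imidazole should give 3-[(tert-butyldimethylsilyl)oxy]-2-{4-[(tert-butyldimethylsilyl)oxy]-3-methoxyphenyl}-4H-pyran-4-one F13.
- Bromine addition across C4a=C8a at −78 °C followed by Et3N elimination should give 8. The weakness of this detour is competing bromination of ring B, which is why it is not the main route.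

## Further compounds

F1 | step 9 | methyl 2-methoxy-2-{5-(tert-butyldimethylsilyloxy)-6-[4-(tert-butyldimethylsilyloxy)-3-methoxyphenyl]-4-oxo-3-[1-(triisopropylsilyloxy)vinyl]-4H-pyran-2-yl}acetate, racemic | COC(=O)C(OC)c1oc(-c2ccc(O[Si](C)(C)C(C)(C)C)c(OC)c2)c(O[Si](C)(C)C(C)(C)C)c(=O)c1C(=C)O[Si](C(C)C)(C(C)C)C(C)C
F2 | step 9 | 2-methoxy-2-{5-(tert-butyldimethylsilyloxy)-6-[4-(tert-butyldimethylsilyloxy)-3-methoxyphenyl]-4-oxo-3-[1-(triisopropylsilyloxy)vinyl]-4H-pyran-2-yl}acetic acid, racemic | OC(=O)C(OC)c1oc(-c2ccc(O[Si](C)(C)C(C)(C)C)c(OC)c2)c(O[Si](C)(C)C(C)(C)C)c(=O)c1C(=C)O[Si](C(C)C)(C(C)C)C(C)C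
F3 | step 9 | 2-methoxy-2-{5-(tert-butyldimethylsilyloxy)-6-[4-(tert-butyldimethylsilyloxy)-3-methoxyphenyl]-4-oxo-3-[1-(triisopropylsilyloxy)vinyl]-4H-pyran-2-yl}acetyl chloride, racemic | ClC(=O)C(OC)c1oc(-c2ccc(O[Si](C)(C)C(C)(C)C)c(OC)c2)c(O[Si](C)(C)C(C)(C)C)c(=O)c1C(=C)O[Si](C(C)C)(C(C)C)C(C)C
F4 | step 8 | pentacarbonyl{[3-(1-ethoxyvinyl)-5-(tert-butyldimethylsilyloxy)-6-(4-(tert-butyldimethylsilyloxy)-3-methoxyphenyl)-4-oxo-4H-pyran-2-yl](methoxy)methylidene}chromium | CCOC(=C)c1c(C(OC)=[Cr](=C=O)(=C=O)(=C=O)(=C=O)=C=O)oc(-c2ccc(O[Si](C)(C)C(C)(C)C)c(OC)c2)c(O[Si](C)(C)C(C)(C)C)c1=O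
F5 | step 8 | pentacarbonyl{[3-acetyl-5-(tert-butyldimethylsilyloxy)-6-(4-(tert-butyldimethylsilyloxy)-3-methoxyphenyl)-4-oxo-4H-pyran-2-yl](methoxy)methylidene}chromium | CC(=O)c1c(C(OC)=[Cr](=C=O)(=C=O)(=C=O)(=C=O)=C=O)oc(-c2ccc(O[Si](C)(C)C(C)(C)C)c(OC)c2)c(O[Si](C)(C)C(C)(C)C)c1=O
F6 | step 3 | (3,4-dibromofuran-2-yl)methanol | OCc1occ(Br)c1Br
F7 | step 3 | 4,5-dibromo-6-hydroxy-2H-pyran-3(6H)-one, racemic | OC1OCC(=O)C(Br)=C1Br
F8 | step 3 | 5-bromo-3-hydroxy-4H-pyran-4-one | O=c1c(Br)cocc1O
F9 | step 3 | 5-bromo-3-hydroxy-2-iodo-4H-pyran-4-one | O=c1c(Br)coc(I)c1O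
F10 | step 4 | (3-bromofuran-2-yl){4-[(tert-butyldimethylsilyl)oxy]-3-methoxyphenyl}methanol, racemic | COc1cc(C(O)c2occc2Br)ccc1O[Si](C)(C)C(C)(C)C
F11 | step 4 | 4-bromo-2-{4-[(tert-butyldimethylsilyl)oxy]-3-methoxyphenyl}-6-hydroxy-2H-pyran-3(6H)-one, racemic, both anomers | COc1cc(C2OC(O)C=C(Br)C2=O)ccc1O[Si](C)(C)C(C)(C)C
F12 | step 4 | 3-hydroxy-2-(4-hydroxy-3-methoxyphenyl)-4H-pyran-4-one | COc1cc(-c2occc(=O)c2O)ccc1O
F13 | step 4 | 3-[(tert-butyldimethylsilyl)oxy]-2-{4-[(tert-butyldimethylsilyl)oxy]-3-methoxyphenyl}-4H-pyran-4-one | COc1cc(-c2occc(=O)c2O[Si](C)(C)C(C)(C)C)ccc1O[Si](C)(C)C(C)(C)C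
A1 | alternative 1 | 4,6-bis(benzyloxy)-2-hydroxy-3-methoxybenzaldehyde | O=Cc1c(O)c(OC)c(OCc2ccccc2)cc1OCc1ccccc1
A2 | alternative 1 | (E)-1-(benzyloxy)-2-methoxy-4-(2-nitroethenyl)benzene | [O-][N+](=O)/C=C/c1ccc(OCc2ccccc2)c(OC)c1
A3 | alternative 1 | 5,7-bis(benzyloxy)-2-[4-(benzyloxy)-3-methoxyphenyl]-8-methoxy-3-nitro-2H-chromene, racemic | [O-][N+](=O)C1=Cc2c(OCc3ccccc3)cc(OCc3ccccc3)c(OC)c2OC1c1ccc(OCc2ccccc2)c(OC)c1
A4 | alternative 2 | 2-(benzoyloxy)-1-[4-(benzoyloxy)-3-methoxyphenyl]-3-[2-hydroxy-5-methoxy-4-(3-methylbut-2-enyloxy)phenyl]propane-1,3-dione, racemic | COc1cc(C(=O)C(OC(=O)c2ccccc2)C(=O)c2ccc(OC(=O)c3ccccc3)c(OC)c2)c(O)cc1OCC=C(C)C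
A5 | alternative 2 | 2-[4-(benzoyloxy)-3-methoxyphenyl]-5-hydroxy-8-methoxy-7-(3-methylbut-2-enyloxy)-4-oxo-4H-chromen-3-yl benzoate | O=c1c(OC(=O)c2ccccc2)c(-c2ccc(OC(=O)c3ccccc3)c(OC)c2)oc2c(OC)c(OCC=C(C)C)cc(O)c12
A6 | alternative 3 | 3-(benzyloxy)-4-{5-(benzyloxy)-6-[4-(benzyloxy)-3-methoxyphenyl]-4-oxo-4H-pyran-2-yl}-4-hydroxycyclobut-2-en-1-one, racemic | O=C1C=C(OCc2ccccc2)C1(O)c1cc(=O)c(OCc2ccccc2)c(-c2ccc(OCc3ccccc3)c(OC)c2)o1
A7 | alternative 3 | 3,7-bis(benzyloxy)-2-[4-(benzyloxy)-3-methoxyphenyl]-5,8-dihydroxy-4H-chromen-4-one | O=c1c(OCc2ccccc2)c(-c2ccc(OCc3ccccc3)c(OC)c2)oc2c(O)c(OCc3ccccc3)cc(O)c12
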